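Ring numbering: C1 carries CO2Me (C7), C2 is the vinylic CH, C3, C4 and C5 carry the acetate, the (R)-2-methylbutanoate and the (S)-3-methylpentanoate, and C6 is the CH2.
Retrosynthetic cuts, in order: the acyl C–O bonds at O5, O4 and O3; C1–C7 (back to a C1 vinyl bromide); the ring bond C2–C3 together with C1–Br; C6–C1 (acetylide plus primary triflate).
Enabling feature: in the cyclohexene the C1=C2 double bond lies directly beside the C3 carbinol. This is the pattern left when the terminal carbon C2 of a C1≡C2 alkyne adds to a C3 aldehyde and a halide caps C1. The trans O4/O5 pair on C4–C5 is the threo diol of D-tartaric acid.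
Forward order: diethyl D-tartrate supplies C3–C6, trimethylsilylacetylene adds C1–C2, the only ring closes in the TiBr4 step, carbon monoxide adds C7, and O3, O4 and O5 (H, PMB and TBS after ring closure) are acylated one after the other.
Stereochemistry: C4 and C5 are carried unchanged from D-tartrate, C3 is set in the ring closure by the titanium chelate between the aldehyde oxygen and O4, and the two side-chain centres come with the purchased acids.
Key step: step 9

Remark: TBS = tert-butyldimethylsilyl and PMB = 4-methoxybenzyl; labels C1–C7 and O3–O5 follow the ring numbering above in all intermediates.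
Remark: both chiral acids are taken as purchasable in enantiopure form, and the acetal carbon of the 4-methoxybenzylidene intermediates is an epimer mixture that has no consequence because it is erased in step 7.

Step 1
Reactants: 1 diethyl D-tartrate, diethyl (2S,3S)-2,3-dihydroxybutanedioate
Product: 2 diethyl (2S,3S)-2-(tert-butyldimethylsilyloxy)-3-hydroxybutanedioate
Conditions: TBSCl (1.0 equiv), imidazole, DMF, 0 °C to rt
Reagents that add atoms: tert-butyldimethylsilyl chloride, CC(C)(C)[Si](C)(C)Cl
Why: Silyl ether formation on a diol whose two hydroxyls are equivalent through the twofold axis can give only one mono-ether (the future O5–TBS), and the bulk of the first silyl group slows a second silylation.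

Step 2
Reactants: 2 diethyl (2S,3S)-2-(tert-butyldimethylsilyloxy)-3-hydroxybutanedioate
Product: 3 ethyl (2S,3R)-2-(tert-butyldimethylsilyloxy)-3,4-dihydroxybutanoate
Conditions: BH3·SMe2 (1.05 equiv), NaBH4 (5 mol %), THF, 0 °C to rt; MeOH
Reagents that add atoms: none
Why: Hydroxyl-directed borane reduction of an α-hydroxy ester: the free O4 hydroxyl forms an alkoxyborane that passes hydride through a five-membered ring to the neighbouring ester carbon (the future C3) only, so the ester beside the silyl ether survives and neither stereocentre is touched.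

Step 3
Reactants: 3 ethyl (2S,3R)-2-(tert-butyldimethylsilyloxy)-3,4-dihydroxybutanoate
Product: 4 ethyl (2S)-2-(tert-butyldimethylsilyloxy)-2-[(4R)-2-(4-methoxyphenyl)-1,3-dioxolan-4-yl]acetate (epimers at dioxolane C2)
Conditions: 4-MeOC6H4CH(OMe)2, PPTS (cat.), CH2Cl2, rt
Reagents that add atoms: 4-methoxybenzaldehyde dimethyl acetal, COc1ccc(cc1)C(OC)OC
Why: Acid-catalysed transacetalisation ties O3 and O4 into a five-membered 4-methoxybenzylidene acetal, which forestalls lactonisation of the primary hydroxyl onto the ester, and the new acetal carbon forms without control because it is erased in step 7.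

Step 4
Reactants: 4 ethyl (2S)-2-(tert-butyldimethylsilyloxy)-2-[(4R)-2-(4-methoxyphenyl)-1,3-dioxolan-4-yl]acetate
Product: 5 (2R)-2-(tert-butyldimethylsilyloxy)-2-[(4R)-2-(4-methoxyphenyl)-1,3-dioxolan-4-yl]ethanol
Conditions: LiBH4, MeOH (1 equiv), Et2O, 0 °C
Reagents that add atoms: none
Why: Ester reduction with LiBH4 brings C6 to the alcohol level while acetal and silyl ether are inert to borohydride, and the weakly basic boron alkoxide formed should not trigger silyl migration from O5.

Step 5
Reactants: 5 (2R)-2-(tert-butyldimethylsilyloxy)-2-[(4R)-2-(4-methoxyphenyl)-1,3-dioxolan-4-yl]ethanol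
Product: 6 (2R)-2-(tert-butyldimethylsilyloxy)-2-[(4R)-2-(4-methoxyphenyl)-1,3-dioxolan-4-yl]ethyl trifluoromethanesulfonate
Conditions: Tf2O, 2,6-lutidine, CH2Cl2, −78 °C; cold aqueous wash, used without chromatography
Reagents that add atoms: trifluoromethanesulfonic anhydride, O=S(=O)(OS(=O)(=O)C(F)(F)F)C(F)(F)F
Why: Sulfonylation of an unhindered primary alcohol with triflic anhydride and a hindered pyridine base at low temperature provides the most reactive leaving group for a carbon that has a branched, oxygenated neighbour.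

Step 6
Reactants: 6 (2R)-2-(tert-butyldimethylsilyloxy)-2-[(4R)-2-(4-methoxyphenyl)-1,3-dioxolan-4-yl]ethyl trifluoromethanesulfonate; 7 trimethylsilylacetylene
Product: 9 (4R)-4-[(1R)-1-(tert-butyldimethylsilyloxy)but-3-yn-1-yl]-2-(4-methoxyphenyl)-1,3-dioxolane, via C-silylated alkyne 8 (not isolated)
Conditions: 7, n-BuLi, THF, −78 °C; then 6, DMPU, −78 to −20 °C; then MeOH, K2CO3, rt
Reagents that add atoms: none
Why: SN2 alkylation of a lithium acetylide by a primary triflate in THF/DMPU, well established for tartrate-derived triflates, forms C6–C1 without involving the C5 stereocentre, and base-catalysed methanolysis of the alkynyl C–Si bond then frees the terminal alkyne while the secondary TBS ether stays.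

Step 7
Reactants: 9 (4R)-4-[(1R)-1-(tert-butyldimethylsilyloxy)but-3-yn-1-yl]-2-(4-methoxyphenyl)-1,3-dioxolane
Product: 10 (2R,3R)-3-(tert-butyldimethylsilyloxy)-2-(4-methoxybenzyloxy)hex-5-yn-1-ol
Conditions: iBu2AlH (3 equiv), CH2Cl2, −78 to 0 °C; aq. potassium sodium tartrate
Reagents that add atoms: none
Why: Regioselective reductive opening of a 4-methoxybenzylidene acetal: aluminium binds the less hindered primary oxygen O3, the acetal C–O3 bond breaks and hydride reduces the oxocarbenium ion left on O4, so that PMB lands on O4 and the C3 alcohol is freed in a single operation.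

Step 8
Reactants: 10 (2R,3R)-3-(tert-butyldimethylsilyloxy)-2-(4-methoxybenzyloxy)hex-5-yn-1-ol
Product: 11 (2S,3R)-3-(tert-butyldimethylsilyloxy)-2-(4-methoxybenzyloxy)hex-5-ynal
Conditions: Dess–Martin periodinane, CH2Cl2, 0 °C to rt; used at once
Reagents that add atoms: none
Why: Dess–Martin oxidation turns the primary alcohol into the aldehyde under non-basic conditions that should leave the epimerisable C4 centre, the alkyne and both ethers untouched.

Step 9
Reactants: 11 (2S,3R)-3-(tert-butyldimethylsilyloxy)-2-(4-methoxybenzyloxy)hex-5-ynal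
Product: 13 (1R,5R,6R)-3-bromo-5-(tert-butyldimethylsilyloxy)-6-(4-methoxybenzyloxy)cyclohex-2-en-1-ol (1,6-cis and 5,6-trans), via tribromotitanium alkoxide 12 (not isolated)
Conditions: TiBr4 (1.2 equiv), 2,6-di-tert-butyl-4-methylpyridine (0.5 equiv), CH2Cl2 (0.02 M), −78 °C; sat. aq. NaHCO3 at −78 °C
Reagents that add atoms: titanium tetrabromide, Br[Ti](Br)(Br)Br
Why: Proposed new method: in 11 titanium is clamped between the carbonyl oxygen and the ether oxygen O4 (five-membered chelate), the terminal alkyne carbon C2 bonds to the activated C3, positive charge builds on the internal carbon C1 and a bromide of the titanium ate complex caps C1 anti to the new C2–C3 bond, which gives alkoxide 12 and, after a cold quench, 13. The closest known reaction type is the alkyne Prins cyclisation with halide capture, in which FeCl3, FeBr3 or titanium tetrahalides close oxocarbenium ions onto terminal alkynes to give 4-halo-5,6-dihydro-2H-pyrans over the same three-atom tether; new here are the all-carbon ring and a chelated α-alkoxy aldehyde as the electrophile. The one ring closes 6-endo-dig, since 5-exo attack through C1 would leave a primary vinyl cation on C2 whereas endo attack places the charge on the substituted carbon, where bromide capture can run in concert with C–C bond formation. C3 is controlled by the chelate: with the O3–C3–C4–O4 torsion held small, the tether through C5 and C6 reaches only the carbonyl face on its own side, the forming carbocycle is cis-fused to the chelate ring, and O3 ends cis to O4 while O4 and O5 stand antiperiplanar (both pseudoaxial) in the transition state. The step needs this chelated path to beat the open chair with a pseudoequatorial carbonyl oxygen, which would give the C3 epimer, and this is secured by a basic benzyl-type ether on O4, a bulky non-coordinating silyl ether on O5 and CH2Cl2 as a non-donor solvent. PMB, TBS and the new allylic C3–O bond must also survive, which is why the mixture stays at −78 °C and a hindered pyridine removes adventitious HBr, and the PMB ring positions that could reach C3 are meta to the methoxy group and thus not activated for Friedel–Crafts closure.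

Step 10
Reactants: 13 (1R,5R,6R)-3-bromo-5-(tert-butyldimethylsilyloxy)-6-(4-methoxybenzyloxy)cyclohex-2-en-1-ol
Product: 14 methyl (3R,4R,5R)-5-(tert-butyldimethylsilyloxy)-3-hydroxy-4-(4-methoxybenzyloxy)cyclohex-1-ene-1-carboxylate
Conditions: Pd(OAc)2 (5 mol %), 1,1'-bis(diphenylphosphino)ferrocene (10 mol %), Et3N, CO (1 atm), MeOH/DMF, 65 °C
Reagents that add atoms: carbon monoxide, [C-]#[O+]; methanol, CO
Why: Palladium-catalysed alkoxycarbonylation of a vinyl halide (oxidative addition of zerovalent palladium into C1–Br, CO insertion, methanolysis of the acyl complex) installs C7, and it is run on the free allylic alcohol so that no allylic ester is present that palladium could ionise.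

Step 11
Reactants: 14 methyl (3R,4R,5R)-5-(tert-butyldimethylsilyloxy)-3-hydroxy-4-(4-methoxybenzyloxy)cyclohex-1-ene-1-carboxylate
Product: 15 methyl (3R,4R,5R)-3-acetoxy-5-(tert-butyldimethylsilyloxy)-4-(4-methoxybenzyloxy)cyclohex-1-ene-1-carboxylate
Conditions: Ac2O, pyridine, DMAP (cat.), CH2Cl2, 0 °C to rt
Reagents that add atoms: acetic anhydride, CC(=O)OC(C)=O
Why: DMAP-catalysed acetylation of the only free hydroxyl, O3, proceeds with retention because the C3–O bond is not broken.

Step 12
Reactants: 15 methyl (3R,4R,5R)-3-acetoxy-5-(tert-butyldimethylsilyloxy)-4-(4-methoxybenzyloxy)cyclohex-1-ene-1-carboxylate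
Product: 16 methyl (3R,4R,5R)-3-acetoxy-5-(tert-butyldimethylsilyloxy)-4-hydroxycyclohex-1-ene-1-carboxylate
Conditions: DDQ, CH2Cl2/pH 7 phosphate buffer, 0 °C
Reagents that add atoms: none
Why: Oxidative PMB ether cleavage with DDQ (hydride abstraction from the electron-rich benzylic position, then hydrolysis) frees O4 under buffered neutral conditions that spare the TBS ether, both esters and the electron-poor alkene.

Step 13
Reactants: 16 methyl (3R,4R,5R)-3-acetoxy-5-(tert-butyldimethylsilyloxy)-4-hydroxycyclohex-1-ene-1-carboxylate; 17 (R)-2-methylbutanoic acid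
Product: 18 methyl (3R,4R,5R)-3-acetoxy-5-(tert-butyldimethylsilyloxy)-4-[(2R)-2-methylbutanoyloxy]cyclohex-1-ene-1-carboxylate
Conditions: 17, DCC, DMAP (cat.), CH2Cl2, 0 °C to rt
Reagents that add atoms: none
Why: Steglich esterification acylates the equatorial O4 hydroxyl, and carbodiimide/DMAP activation of simple α-branched alkanoic acids is known to keep the α-centre intact as long as no acid chloride and no tertiary amine base are involved.

Step 14
Reactants: 18 methyl (3R,4R,5R)-3-acetoxy-5-(tert-butyldimethylsilyloxy)-4-[(2R)-2-methylbutanoyloxy]cyclohex-1-ene-1-carboxylate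
Product: 19 methyl (3R,4S,5R)-3-acetoxy-5-hydroxy-4-[(2R)-2-methylbutanoyloxy]cyclohex-1-ene-1-carboxylate
Conditions: HF·pyridine, pyridine, THF, 0 °C to rt (plastic vessel)
Reagents that add atoms: none
Why: Fluoride-mediated desilylation with buffered HF·pyridine removes the secondary TBS ether in a weakly acidic medium, in which acyl migration from O4 to O5 and elimination toward an arene (both base-promoted) should stay slow.

Step 15
Reactants: 19 methyl (3R,4S,5R)-3-acetoxy-5-hydroxy-4-[(2R)-2-methylbutanoyloxy]cyclohex-1-ene-1-carboxylate; 20 (S)-3-methylpentanoic acid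
Product: 21 methyl (3R,4S,5R)-3-acetoxy-4-[(2R)-2-methylbutanoyloxy]-5-[(3S)-3-methylpentanoyloxy]cyclohex-1-ene-1-carboxylate (CNP0188172.1)
Conditions: 20, DCC, DMAP (cat.), CH2Cl2, 0 °C to rt
Reagents that add atoms: none
Why: A second Steglich esterification acylates the last free hydroxyl, O5, with an acid whose stereocentre is β to the carboxyl group and therefore cannot epimerise, which completes the target.

Compound list
1 | diethyl D-tartrate, diethyl (2S,3S)-2,3-dihydroxybutanedioate | CCOC(=O)[C@@H](O)[C@H](O)C(=O)OCC | starting material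
2 | diethyl (2S,3S)-2-(tert-butyldimethylsilyloxy)-3-hydroxybutanedioate | CCOC(=O)[C@@H](O)[C@H](O[Si](C)(C)C(C)(C)C)C(=O)OCC | intermediate
3 | ethyl (2S,3R)-2-(tert-butyldimethylsilyloxy)-3,4-dihydroxybutanoate | OC[C@@H](O)[C@H](O[Si](C)(C)C(C)(C)C)C(=O)OCC | intermediate
4 | ethyl (2S)-2-(tert-butyldimethylsilyloxy)-2-[(4R)-2-(4-methoxyphenyl)-1,3-dioxolan-4-yl]acetate (epimers at dioxolane C2) | O1C(c2ccc(OC)cc2)OC[C@@H]1[C@H](O[Si](C)(C)C(C)(C)C)C(=O)OCC | intermediate
5 | (2R)-2-(tert-butyldimethylsilyloxy)-2-[(4R)-2-(4-methoxyphenyl)-1,3-dioxolan-4-yl]ethanol | O1C(c2ccc(OC)cc2)OC[C@@H]1[C@H](O[Si](C)(C)C(C)(C)C)CO | intermediate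
6 | (2R)-2-(tert-butyldimethylsilyloxy)-2-[(4R)-2-(4-methoxyphenyl)-1,3-dioxolan-4-yl]ethyl trifluoromethanesulfonate | O1C(c2ccc(OC)cc2)OC[C@@H]1[C@H](O[Si](C)(C)C(C)(C)C)COS(=O)(=O)C(F)(F)F | intermediate
7 | trimethylsilylacetylene | C#C[Si](C)(C)C | starting material
8 | (4R)-4-[(1R)-1-(tert-butyldimethylsilyloxy)-4-(trimethylsilyl)but-3-yn-1-yl]-2-(4-methoxyphenyl)-1,3-dioxolane | O1C(c2ccc(OC)cc2)OC[C@@H]1[C@H](O[Si](C)(C)C(C)(C)C)CC#C[Si](C)(C)C | intermediate
9 | (4R)-4-[(1R)-1-(tert-butyldimethylsilyloxy)but-3-yn-1-yl]-2-(4-methoxyphenyl)-1,3-dioxolane | O1C(c2ccc(OC)cc2)OC[C@@H]1[C@H](O[Si](C)(C)C(C)(C)C)CC#C | intermediate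
10 | (2R,3R)-3-(tert-butyldimethylsilyloxy)-2-(4-methoxybenzyloxy)hex-5-yn-1-ol | OC[C@@H](OCc1ccc(OC)cc1)[C@H](O[Si](C)(C)C(C)(C)C)CC#C | intermediate
11 | (2S,3R)-3-(tert-butyldimethylsilyloxy)-2-(4-methoxybenzyloxy)hex-5-ynal | O=C[C@@H](OCc1ccc(OC)cc1)[C@H](O[Si](C)(C)C(C)(C)C)CC#C | intermediate
12 | tribromotitanium alkoxide of 13 (titanium on O3) | BrC1=C[C@@H](O[Ti](Br)(Br)Br)[C@@H](OCc2ccc(OC)cc2)[C@H](O[Si](C)(C)C(C)(C)C)C1 | intermediate
13 | (1R,5R,6R)-3-bromo-5-(tert-butyldimethylsilyloxy)-6-(4-methoxybenzyloxy)cyclohex-2-en-1-ol | BrC1=C[C@@H](O)[C@@H](OCc2ccc(OC)cc2)[C@H](O[Si](C)(C)C(C)(C)C)C1 | intermediate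
14 | methyl (3R,4R,5R)-5-(tert-butyldimethylsilyloxy)-3-hydroxy-4-(4-methoxybenzyloxy)cyclohex-1-ene-1-carboxylate | COC(=O)C1=C[C@@H](O)[C@@H](OCc2ccc(OC)cc2)[C@H](O[Si](C)(C)C(C)(C)C)C1 | intermediate
15 | methyl (3R,4R,5R)-3-acetoxy-5-(tert-butyldimethylsilyloxy)-4-(4-methoxybenzyloxy)cyclohex-1-ene-1-carboxylate | COC(=O)C1=C[C@@H](OC(C)=O)[C@@H](OCc2ccc(OC)cc2)[C@H](O[Si](C)(C)C(C)(C)C)C1 | intermediate
16 | methyl (3R,4R,5R)-3-acetoxy-5-(tert-butyldimethylsilyloxy)-4-hydroxycyclohex-1-ene-1-carboxylate | COC(=O)C1=C[C@@H](OC(C)=O)[C@@H](O)[C@H](O[Si](C)(C)C(C)(C)C)C1 | intermediate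
17 | (R)-2-methylbutanoic acid | CC[C@@H](C)C(=O)O | starting material
18 | methyl (3R,4R,5R)-3-acetoxy-5-(tert-butyldimethylsilyloxy)-4-[(2R)-2-methylbutanoyloxy]cyclohex-1-ene-1-carboxylate | COC(=O)C1=C[C@@H](OC(C)=O)[C@@H](OC(=O)[C@H](C)CC)[C@H](O[Si](C)(C)C(C)(C)C)C1 | intermediate
19 | methyl (3R,4S,5R)-3-acetoxy-5-hydroxy-4-[(2R)-2-methylbutanoyloxy]cyclohex-1-ene-1-carboxylate | COC(=O)C1=C[C@@H](OC(C)=O)[C@@H](OC(=O)[C@H](C)CC)[C@H](O)C1 | intermediate
20 | (S)-3-methylpentanoic acid | CC[C@H](C)CC(=O)O | starting material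
21 | methyl (3R,4S,5R)-3-acetoxy-4-[(2R)-2-methylbutanoyloxy]-5-[(3S)-3-methylpentanoyloxy]cyclohex-1-ene-1-carboxylate | CC[C@H](C)CC(=O)O[C@@H]1CC(C(=O)OC)=C[C@@H](OC(C)=O)[C@H]1OC(=O)[C@H](C)CC | target

Total step count: 15. Longest linear sequence: 15 steps (1 to 21); 7, 17 and 20 are purchased.

Steps most likely to fail

Step 9. Three things may go wrong. The Lewis acid may strip the PMB group before the ring closes. Closure through an open, non-chelated chair may erode the facial selectivity at C3. The new allylic titanium alkoxide may ionise.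
- The fallback closes the ring by olefin metathesis at C1=C2 in place of the cationic closure, uses known reactions only, and sets out from 11.
- Chelate-controlled addition of vinylmagnesium bromide (MgBr2·OEt2, CH2Cl2, −78 °C) should give the 3,4-syn enynol F1. Its C3 configuration is opposite to the one needed, because an external nucleophile enters the chelate from the face turned away from C5.
- Markovnikov hydromethoxycarbonylation of the terminal alkyne (Pd(OAc)2, 2-(diphenylphosphino)pyridine, catalytic MeSO3H, CO, MeOH) gives the α-substituted acrylate F2.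
- Ring-closing metathesis with the second-generation Grubbs catalyst gives the C3-epimeric hydroxy ester F3.
- A Mitsunobu reaction with acetic acid (PPh3, DIAD) inverts C3 and installs the acetate in one operation, which rejoins the route at 15.

Step 13. The acetyl group may migrate from O3 to the freshly liberated cis O4 hydroxyl under DMAP. Acylation in the crowded position may be sluggish, and slow acylation gives the activated α-branched acid time to epimerise.
- The fallback postpones the acetate so that O4 is acylated while it has no acyl neighbour, and sets out from 14.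
- O3 is masked as the triethylsilyl ether F4 (TESCl, imidazole).
- DDQ frees O4 to give the alcohol F5, flanked only by silyl ethers.
- Steglich esterification with 17 gives the 4-O-acyl bis-silyl ether F6.
- Selective methanolysis of the TES group (PPTS, MeOH, 0 °C) gives the C3 alcohol F7.
- Immediate acetylation (Ac2O, pyridine) comes back to the route at 18.

Step 6. The triflate may decompose through participation of the acetal oxygen O3 (five-membered oxonium formation), or it may suffer elimination instead of substitution.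
- The fallback forms C6–C1 by epoxide opening instead of sulfonate displacement and sets out from 5.
- TBAF removes the silyl group to give the diol F8.
- Bu2SnO-catalysed tosylation (TsCl, Et3N) marks the primary hydroxyl as the tosylate F9.
- K2CO3 in MeOH closes the terminal epoxide F10 with retention at C5.
- Lithium acetylide–ethylenediamine complex in DMSO opens it at C6 to the homopropargylic alcohol F11.
- Silylation (TBSCl, imidazole) returns to the route at 9.

Further compounds
F1 | step 9 | (3S,4R,5R)-5-(tert-butyldimethylsilyloxy)-4-(4-methoxybenzyloxy)oct-1-en-7-yn-3-ol | C=C[C@H](O)[C@@H](OCc1ccc(OC)cc1)[C@H](O[Si](C)(C)C(C)(C)C)CC#C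
F2 | step 9 | methyl (4R,5R,6S)-4-(tert-butyldimethylsilyloxy)-6-hydroxy-5-(4-methoxybenzyloxy)-2-methylideneoct-7-enoate | C=C[C@H](O)[C@@H](OCc1ccc(OC)cc1)[C@H](O[Si](C)(C)C(C)(C)C)CC(=C)C(=O)OC
F3 | step 9 | methyl (3S,4R,5R)-5-(tert-butyldimethylsilyloxy)-3-hydroxy-4-(4-methoxybenzyloxy)cyclohex-1-ene-1-carboxylate | COC(=O)C1=C[C@H](O)[C@@H](OCc2ccc(OC)cc2)[C@H](O[Si](C)(C)C(C)(C)C)C1
F4 | step 13 | methyl (3R,4S,5R)-5-(tert-butyldimethylsilyloxy)-4-(4-methoxybenzyloxy)-3-(triethylsilyloxy)cyclohex-1-ene-1-carboxylate | COC(=O)C1=C[C@@H](O[Si](CC)(CC)CC)[C@@H](OCc2ccc(OC)cc2)[C@H](O[Si](C)(C)C(C)(C)C)C1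
F5 | step 13 | methyl (3R,4S,5R)-5-(tert-butyldimethylsilyloxy)-4-hydroxy-3-(triethylsilyloxy)cyclohex-1-ene-1-carboxylate | COC(=O)C1=C[C@@H](O[Si](CC)(CC)CC)[C@@H](O)[C@H](O[Si](C)(C)C(C)(C)C)C1
F6 | step 13 | methyl (3R,4S,5R)-5-(tert-butyldimethylsilyloxy)-4-[(2R)-2-methylbutanoyloxy]-3-(triethylsilyloxy)cyclohex-1-ene-1-carboxylate | COC(=O)C1=C[C@@H](O[Si](CC)(CC)CC)[C@@H](OC(=O)[C@H](C)CC)[C@H](O[Si](C)(C)C(C)(C)C)C1
F7 | step 13 | methyl (3R,4R,5R)-5-(tert-butyldimethylsilyloxy)-3-hydroxy-4-[(2R)-2-methylbutanoyloxy]cyclohex-1-ene-1-carboxylate | COC(=O)C1=C[C@@H](O)[C@@H](OC(=O)[C@H](C)CC)[C@H](O[Si](C)(C)C(C)(C)C)C1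
F8 | step 6 | (1R)-1-[(4R)-2-(4-methoxyphenyl)-1,3-dioxolan-4-yl]ethane-1,2-diol | O1C(c2ccc(OC)cc2)OC[C@@H]1[C@H](O)CO
F9 | step 6 | (2R)-2-hydroxy-2-[(4R)-2-(4-methoxyphenyl)-1,3-dioxolan-4-yl]ethyl 4-methylbenzenesulfonate | O1C(c2ccc(OC)cc2)OC[C@@H]1[C@H](O)COS(=O)(=O)c3ccc(C)cc3
F10 | step 6 | (4R)-2-(4-methoxyphenyl)-4-[(2R)-oxiran-2-yl]-1,3-dioxolane | O1C(c2ccc(OC)cc2)OC[C@@H]1[C@H]3CO3
F11 | step 6 | (1R)-1-[(4R)-2-(4-methoxyphenyl)-1,3-dioxolan-4-yl]but-3-yn-1-ol | O1C(c2ccc(OC)cc2)OC[C@@H]1[C@H](O)CC#C
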